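**Plan**

- Retrosynthetic cuts, in order: the acetate C–O bond; the ring bond between the aromatic carbon and the acetoxy-bearing CH (arene + aldehyde); the aryl–spiro-carbon bond (phenol para carbon + 1,2,3-trimethoxybenzene); the ArCH2–CH bond (bromophenol + alkylzinc); the CH(CH3)–CH(CH3) bond (imide enolate + lactate triflate).
- Forward: the two methyl-bearing carbons are joined by enolate alkylation and reduced to the C2-symmetric (2S,3S)-diol, which is differentiated as its trans-lactone, opened to an iodo ester and joined to the syringyl ring. Oxidative dearomatisation then creates the dienone ring with its quaternary carbon, and the seven-membered ring closes last.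
- Enabling feature: the 2,3,4-trimethoxyphenyl ring on the spiro carbon has a single ortho CH (its C-6, para to the central OMe), held by the four-carbon chain within reach of the aldehyde carbon. The two carbons this ring uses are those that 1,2,3-trimethoxybenzene offers to electrophiles: C-4 (ortho/para to OMe) first, then the neighbouring C-5, imposed by the tether.
- Stereochemistry: one methyl-bearing centre comes from the (4R)-benzyloxazolidinone auxiliary, the other from ethyl (S)-lactate by SN2 inversion; the carbinol centre is set by substrate control in the ring closure; the spiro carbon is not a stereocentre.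

Key step: step 9

Step 1
Reactants: 1 ethyl (2S)-2-hydroxypropanoate (ethyl (S)-lactate)
Product: 2 ethyl (2S)-2-{[(trifluoromethyl)sulfonyl]oxy}propanoate
Conditions: Tf2O (1.05 equiv), 2,6-lutidine (1.1 equiv), CH2Cl2, −78 to 0 °C
Reagents that add atoms: trifluoromethanesulfonic anhydride O=S(=O)(OS(=O)(=O)C(F)(F)F)C(F)(F)F
Why: O-sulfonylation (triflation) of the secondary alcohol with a hindered pyridine base forms only the O–S bond, so the S configuration of the lactate carbon should be retained, and the triflate is used at once after a cold wash and short filtration.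

Step 2
Reactants: 3 (4R)-4-benzyl-3-propanoyl-1,3-oxazolidin-2-one; 2 ethyl (2S)-2-{[(trifluoromethyl)sulfonyl]oxy}propanoate
Product: 5 (4R)-4-benzyl-3-[(2S,3S)-4-ethoxy-2,3-dimethyl-4-oxobutanoyl]-1,3-oxazolidin-2-one, via sodium Z-enolate 4 (not isolated)
Conditions: NaN(SiMe3)2 (1.05 equiv), THF, −78 °C; then 2 (1.2 equiv), −78 to −40 °C
Reagents that add atoms: none
Why: in this Evans auxiliary-controlled enolate alkylation the chelated Z-enolate should be attacked on the face remote from the benzyl group, which sets the imide α-carbon as S, while SN2 displacement of the triflate inverts the lactate carbon (descriptor S after the change of priorities), so the syn-2,3-dimethylsuccinate should result.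

Step 3
Reactants: 5 (4R)-4-benzyl-3-[(2S,3S)-4-ethoxy-2,3-dimethyl-4-oxobutanoyl]-1,3-oxazolidin-2-one
Product: 6 (2S,3S)-2,3-dimethylbutane-1,4-diol
Conditions: LiBH4 (3 equiv), MeOH (3 equiv), THF, 0 °C to rt
Reagents that add atoms: none
Why: borohydride reduction of the imide at its exocyclic carbonyl and of the ethyl ester to primary alcohols releases the C2-symmetric diol, the auxiliary and ethanol under conditions that do not enolise the α-stereocentres.

Step 4
Reactants: 6 (2S,3S)-2,3-dimethylbutane-1,4-diol
Product: 8 (3S,4S)-3,4-dimethyloxolan-2-one, via lactol 7 (not isolated)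
Conditions: TEMPO (10 mol%), PhI(OAc)2 (2.3 equiv), CH2Cl2, rt
Reagents that add atoms: none
Why: oxoammonium oxidation of a 1,4-diol (oxidative lactonisation) runs through the hydroxy aldehyde and its lactol to the γ-lactone, and because the diol is C2-symmetric either hydroxyl gives the same trans-lactone, which differentiates the two chain ends without a protecting group.

Step 5
Reactants: 8 (3S,4S)-3,4-dimethyloxolan-2-one
Product: 10 ethyl (2S,3S)-4-iodo-2,3-dimethylbutanoate, via trimethylsilyl ester 9 (not isolated)
Conditions: Me3SiI, MeCN, 50 °C; then EtOH, rt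
Reagents that add atoms: iodotrimethylsilane C[Si](C)(C)I; ethanol CCO
Why: O-silylation of the lactone carbonyl and SN2 attack of iodide at the O–CH2 carbon (silyl iodide lactone opening) give the ω-iodo silyl ester, which the HI formed on adding ethanol converts to the ethyl ester by Fischer esterification, the stereocentres being spectators.

Step 6
Reactants: 10 ethyl (2S,3S)-4-iodo-2,3-dimethylbutanoate; 11 4-bromo-2,6-dimethoxyphenol
Product: 13 ethyl (2S,3R)-4-(4-hydroxy-3,5-dimethoxyphenyl)-2,3-dimethylbutanoate, via alkylzinc iodide 12 (not isolated)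
Conditions: Zn dust, LiCl, THF, 40 °C; then 11, Pd(OAc)2 (2 mol%), SPhos (4 mol%), THF, rt, slow addition of the zinc reagent
Reagents that add atoms: none
Why: zinc insertion into the primary C–I bond tolerates the ester, and the Negishi coupling (Pd(OAc)2/SPhos, reduced in the flask to zerovalent palladium) should outrun protonation of the alkylzinc by the free phenol when the zinc reagent is added slowly, so the sp3–sp2 bond forms without a protecting group and the change of descriptor from 3S to 3R reflects only the new substituent priorities.

Step 7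
Reactants: 13 ethyl (2S,3R)-4-(4-hydroxy-3,5-dimethoxyphenyl)-2,3-dimethylbutanoate
Product: 14 (2S,3R)-4-(4-hydroxy-3,5-dimethoxyphenyl)-2,3-dimethylbutanal
Conditions: i-Bu2AlH (2.3 equiv), CH2Cl2, −78 °C; MeOH, then aqueous potassium sodium tartrate
Reagents that add atoms: none
Why: after one equivalent has deprotonated the phenol, partial hydride reduction of the ester at −78 °C should stop at the aldehyde oxidation level, and the cold, neutral work-up avoids epimerisation of the α-methyl centre.

Step 8
Reactants: 14 (2S,3R)-4-(4-hydroxy-3,5-dimethoxyphenyl)-2,3-dimethylbutanal; 15 1,2,3-trimethoxybenzene (5 equiv)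
Product: 16 4-[(2R,3S)-2,3-dimethyl-4-oxobutyl]-2,6-dimethoxy-4-(2,3,4-trimethoxyphenyl)cyclohexa-2,5-dien-1-one
Conditions: PhI(OAc)2 (1.05 equiv), (CF3)2CHOH, −20 to 0 °C, 15 min
Reagents that add atoms: none
Why: two-electron oxidation of the phenol by the trivalent iodine reagent in the cation-stabilising, non-nucleophilic fluoro alcohol makes the alkyl-bearing para carbon electrophilic, and the excess arene should attack it through C-4 (ortho and para to methoxy groups) in an intermolecular oxidative Friedel–Crafts dearomatisation that avoids the two methoxy-bearing ortho carbons and creates the quaternary carbon of the symmetric dienone.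

Step 9
Reactants: 16 4-[(2R,3S)-2,3-dimethyl-4-oxobutyl]-2,6-dimethoxy-4-(2,3,4-trimethoxyphenyl)cyclohexa-2,5-dien-1-one
Product: 18 (7R,8S,9R)-2,3,3',4,5'-pentamethoxy-7,8-dimethyl-4'-oxo-6,7,8,9-tetrahydrospiro[benzo[7]annulene-5,1'-cyclohexa[2,5]dien]-9-yl acetate (the target CNP0143674.1), via chloro(methyl)aluminium alkoxide 17 (not isolated)
Conditions: Me2AlCl (3 equiv), CH2Cl2, −78 to −40 °C; then pyridine, DMAP, Ac2O, −78 to 0 °C
Reagents that add atoms: acetic anhydride CC(=O)OC(C)=O
Why: Me2AlCl coordinates the aldehyde oxygen (the first equivalents are taken up by the dienone carbonyl), the activated carbonyl carbon is attacked by the arene, and the arenium proton leaves as methane through an Al–CH3 bond, so the carbinol is held as the non-ionisable aluminium alkoxide 17, which is acetylated in the same flask. The closest known reaction types are the Lewis-acid-mediated intramolecular Friedel–Crafts hydroxyalkylation (carbonyl–arene cyclisation) of aryl-tethered aldehydes and the acetylation of aluminium alkoxides with Ac2O/pyridine/DMAP known from reductive acetylation of esters. The benzo-fused seven-membered ring closes by 7-exo-trig attack of the aromatic carbon on the C=O carbon, with the tether running through the quaternary spiro carbon. The new carbinol centre is set by substrate control from the two methyl-bearing centres: in the chair-like transition state both methyl groups and the aluminium-bound oxygen are pseudo-equatorial, which places oxygen trans to the adjacent methyl group and should give the 9R configuration, and acetylation does not touch the C–O bond. Site selectivity is secured by the substrate, because the attacking carbon is the only aromatic CH ortho to the spiro carbon while the other CH is meta and cannot reach the aldehyde; chemoselectivity over methyl transfer, aldehyde enolisation and dienone–phenol rearrangement rests on the low temperature and on the aluminium reagent acting as proton scavenger.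

**Compound list**

1 | ethyl (2S)-2-hydroxypropanoate (ethyl (S)-lactate) | C[C@H](O)C(=O)OCC | starting material
2 | ethyl (2S)-2-{[(trifluoromethyl)sulfonyl]oxy}propanoate | CCOC(=O)[C@H](C)OS(=O)(=O)C(F)(F)F | intermediate
3 | (4R)-4-benzyl-3-propanoyl-1,3-oxazolidin-2-one | CCC(=O)N1[C@H](Cc2ccccc2)COC1=O | starting material
4 | sodium Z-enolate of 3 | C/C=C(\O[Na])N1[C@H](Cc2ccccc2)COC1=O | intermediate
5 | (4R)-4-benzyl-3-[(2S,3S)-4-ethoxy-2,3-dimethyl-4-oxobutanoyl]-1,3-oxazolidin-2-one | CCOC(=O)[C@@H](C)[C@H](C)C(=O)N1[C@H](Cc2ccccc2)COC1=O | intermediate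
6 | (2S,3S)-2,3-dimethylbutane-1,4-diol | OC[C@@H](C)[C@H](C)CO | intermediate
7 | (3S,4S)-3,4-dimethyloxolan-2-ol (anomeric mixture) | O1C[C@@H](C)[C@H](C)C1O | intermediate
8 | (3S,4S)-3,4-dimethyloxolan-2-one | O1C[C@@H](C)[C@H](C)C1=O | intermediate
9 | trimethylsilyl (2S,3S)-4-iodo-2,3-dimethylbutanoate | IC[C@@H](C)[C@H](C)C(=O)O[Si](C)(C)C | intermediate
10 | ethyl (2S,3S)-4-iodo-2,3-dimethylbutanoate | IC[C@@H](C)[C@H](C)C(=O)OCC | intermediate
11 | 4-bromo-2,6-dimethoxyphenol | Oc1c(OC)cc(Br)cc1OC | starting material
12 | [(2S,3S)-4-ethoxy-2,3-dimethyl-4-oxobutyl]zinc iodide | I[Zn]C[C@@H](C)[C@H](C)C(=O)OCC | intermediate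
13 | ethyl (2S,3R)-4-(4-hydroxy-3,5-dimethoxyphenyl)-2,3-dimethylbutanoate | COc1cc(C[C@@H](C)[C@H](C)C(=O)OCC)cc(OC)c1O | intermediate
14 | (2S,3R)-4-(4-hydroxy-3,5-dimethoxyphenyl)-2,3-dimethylbutanal | COc1cc(C[C@@H](C)[C@H](C)C=O)cc(OC)c1O | intermediate
15 | 1,2,3-trimethoxybenzene | COc1cccc(OC)c1OC | starting material
16 | 4-[(2R,3S)-2,3-dimethyl-4-oxobutyl]-2,6-dimethoxy-4-(2,3,4-trimethoxyphenyl)cyclohexa-2,5-dien-1-one | COC1=CC(C=C(OC)C1=O)(C[C@@H](C)[C@H](C)C=O)c1ccc(OC)c(OC)c1OC | intermediate
17 | chloro(methyl)aluminium alkoxide of the (7R,8S,9R)-9-hydroxy spiro dienone | COC1=CC2(C=C(OC)C1=O)C[C@@H](C)[C@H](C)[C@@H](O[Al](C)Cl)c1cc(OC)c(OC)c(OC)c12 | intermediate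
18 | (7R,8S,9R)-2,3,3',4,5'-pentamethoxy-7,8-dimethyl-4'-oxo-6,7,8,9-tetrahydrospiro[benzo[7]annulene-5,1'-cyclohexa[2,5]dien]-9-yl acetate | COC1=CC2(C=C(OC)C1=O)C[C@@H](C)[C@H](C)[C@@H](OC(C)=O)c1cc(OC)c(OC)c(OC)c12 | target

**Step count**

Total steps: 9. Longest linear sequence: 9 (1 to 18); compounds 3, 11 and 15 enter as purchased materials.

**Steps most likely to fail**

Step 8. The arene may attack the oxidised phenol at the wrong site, or the cation may lose a benzylic proton to a quinone methide that is then arylated at the benzylic carbon; a second arylation of the product ring is also possible. The fallback separates oxidation from C–C bond formation. Setting out from 14, oxidation with PhI(OAc)2 in MeOH at −20 °C should give the quinone monoketal 4-[(2R,3S)-2,3-dimethyl-4-oxobutyl]-2,6,6-trimethoxycyclohexa-2,4-dien-1-one F1, which is used without storage. Treating F1 with 15 and BF3·OEt2 in CH2Cl2/(CF3)2CHOH at −40 °C, in the absence of any oxidant, should then bring about an acid-promoted allylic (SN2'-type) substitution of one ketal methoxy group by the arene at the alkyl-bearing carbon. This is the known arylation of quinone monoketals, and the sequence comes back to the route at 16.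

Step 9. The aromatic carbon is activated only by the twisted central methoxy group, so ring closure may be slower than methyl transfer from aluminium to the aldehyde, enolisation next to the aldehyde, or Lewis-acid-induced aryl migration in the dienone; facial selectivity at the carbonyl may also be poor. The fallback reverses the polarity. Setting out from 14, the conditions of step 8 with 5-iodo-1,2,3-trimethoxybenzene in place of 15 should give 4-[(2R,3S)-2,3-dimethyl-4-oxobutyl]-4-(6-iodo-2,3,4-trimethoxyphenyl)-2,6-dimethoxycyclohexa-2,5-dien-1-one F2. An intramolecular Nozaki–Hiyama–Kishi reaction (CrCl2, catalytic NiCl2, DMF, rt) would add the aryl carbon to the aldehyde under neutral conditions to give (7R,8S,9R)-9-hydroxy-2,3,3',4,5'-pentamethoxy-7,8-dimethyl-6,7,8,9-tetrahydrospiro[benzo[7]annulene-5,1'-cyclohexa[2,5]dien]-4'-one F3. Acetylation of F3 (Ac2O, pyridine, DMAP) comes back to the route at 18.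

Step 6. The free phenol may protonate the alkylzinc faster than transmetalation occurs, and the zinc phenoxide formed makes the aryl bromide so electron-rich that oxidative addition may stall. The fallback masks the acidic proton. Setting out from 11, silylation (t-BuMe2SiCl, imidazole, DMF, rt) should give (4-bromo-2,6-dimethoxyphenoxy)(tert-butyl)dimethylsilane F4. Negishi coupling of F4 with the zinc reagent 12 under the catalyst of step 6 should give ethyl (2S,3R)-4-{4-[(tert-butyldimethylsilyl)oxy]-3,5-dimethoxyphenyl}-2,3-dimethylbutanoate F5. Cleavage of the silyl ether of F5 (Bu4NF, AcOH, THF, 0 °C) comes back to the route at 13.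

**Further compounds**

F1 | step 8 | 4-[(2R,3S)-2,3-dimethyl-4-oxobutyl]-2,6,6-trimethoxycyclohexa-2,4-dien-1-one | COC1=CC(C[C@@H](C)[C@H](C)C=O)=CC(OC)(OC)C1=O
F2 | step 9 | 4-[(2R,3S)-2,3-dimethyl-4-oxobutyl]-4-(6-iodo-2,3,4-trimethoxyphenyl)-2,6-dimethoxycyclohexa-2,5-dien-1-one | COC1=CC(C=C(OC)C1=O)(C[C@@H](C)[C@H](C)C=O)c1c(I)cc(OC)c(OC)c1OC
F3 | step 9 | (7R,8S,9R)-9-hydroxy-2,3,3',4,5'-pentamethoxy-7,8-dimethyl-6,7,8,9-tetrahydrospiro[benzo[7]annulene-5,1'-cyclohexa[2,5]dien]-4'-one | COC1=CC2(C=C(OC)C1=O)C[C@@H](C)[C@H](C)[C@@H](O)c1cc(OC)c(OC)c(OC)c12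
F4 | step 6 | (4-bromo-2,6-dimethoxyphenoxy)(tert-butyl)dimethylsilane | COc1cc(Br)cc(OC)c1O[Si](C)(C)C(C)(C)C
F5 | step 6 | ethyl (2S,3R)-4-{4-[(tert-butyldimethylsilyl)oxy]-3,5-dimethoxyphenyl}-2,3-dimethylbutanoate | COc1cc(C[C@@H](C)[C@H](C)C(=O)OCC)cc(OC)c1O[Si](C)(C)C(C)(C)C
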